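**Retrosynthetic overview**

1. Feature: number the carbocycle C1 (carbon of C=CH2), C2, C3, C4 (CHBr), C5 (CMe2), C6 (CH carrying the benzylic C7). The run C1–C5 with Br on C4 is the carbon chain of a 5-bromo-6,6-dimethyl-δ-lactone, whose ring oxygen is bonded to C5 at the place C6 must take.
2. End game: C1=CH2 from the C1 ketone by non-basic methylenation; the hydroquinone from its dimethyl ether.
3. Key disconnection C5–C6: the cis bromoketone from the (R,Z)-2-alkylidene-5-bromo-6,6-dimethyloxane by a Lewis-acid 1,3 shift from oxygen to carbon (O–C5 broken, C5–C6 made).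
4. Enol ether from the (R)-bromolactone (asymmetric 6-endo bromolactonisation of 5-methylhex-4-enoic acid) and ArCH2CHBr2 (benzylic bromide plus LiCHBr2) by Takai–Utimoto alkylidenation.
5. Ring order: the arene is bought; the oxane ring is made first (step 1, sets C4); the carbocycle second (step 7, sets C6 while the oxane opens).

Key step: step 7

Assumption: the sense of induction of the bromolactonisation catalyst on this gem-dimethyl alkene is not presumed; the pseudo-enantiomeric catalyst that gives (R)-2 is chosen after a trial run.

**Route**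

Step 1
Reactants: 1 5-methylhex-4-enoic acid
Product: 2 (R)-5-bromo-6,6-dimethyloxan-2-one
Conditions: NBS (1.1 equiv), cinchona-alkaloid amino-thiocarbamate catalyst (10 mol %), CHCl3–PhMe, −78 °C
Reagents that add atoms: N-bromosuccinimide, O=C1CCC(=O)N1Br
Why: Catalytic asymmetric bromolactonisation: the bifunctional catalyst delivers Br+ to one alkene face while holding the carboxylate, which opens the bromonium at the gem-dimethyl carbon (Markovnikov, 6-endo) to the δ-lactone, so the CHBr centre (R) is set by the catalyst and its enantiomeric purity is checked on a chiral phase before going on.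

Step 2
Reactants: 3 2,5-dimethoxybenzaldehyde
Product: 4 4-bromo-2,5-dimethoxybenzaldehyde
Conditions: Br2 (1.1 equiv), AcOH, rt; recrystallise
Reagents that add atoms: bromine, BrBr
Why: Electrophilic aromatic bromination should go ortho to the 5-methoxy group at the unhindered position para to the formyl group, and a minor 6-bromo isomer is removed by crystallisation.

Step 3
Reactants: 4 4-bromo-2,5-dimethoxybenzaldehyde
Product: 5 (4-bromo-2,5-dimethoxyphenyl)methanol
Conditions: NaBH4, MeOH, 0 °C
Reagents that add atoms: none
Why: Borohydride reduction of an aryl aldehyde, to which the aryl bromide and the ethers are inert.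

Step 4
Reactants: 5 (4-bromo-2,5-dimethoxyphenyl)methanol
Product: 6 1-bromo-4-(bromomethyl)-2,5-dimethoxybenzene
Conditions: PBr3 (0.4 equiv), CH2Cl2, 0 °C
Reagents that add atoms: phosphorus tribromide, BrP(Br)Br
Why: Bromination of an electron-rich benzylic alcohol through its phosphite ester, a standard substitution.

Step 5
Reactants: 6 1-bromo-4-(bromomethyl)-2,5-dimethoxybenzene; 7 dibromomethane
Product: 9 1-bromo-4-(2,2-dibromoethyl)-2,5-dimethoxybenzene, via dibromomethyllithium 8 (not isolated)
Conditions: 7, LDA, THF, −95 °C; then 6, −95 → −60 °C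
Reagents that add atoms: none
Why: Deprotonation of CH2Br2 gives the carbenoid LiCHBr2, which is alkylated by the reactive benzylic bromide below its decomposition temperature (carbenoid alkylation), and the aryl bromide is safe because no alkyllithium is present.

Step 6
Reactants: 2 (R)-5-bromo-6,6-dimethyloxan-2-one; 9 1-bromo-4-(2,2-dibromoethyl)-2,5-dimethoxybenzene
Product: 10 (2Z,5R)-5-bromo-2-[2-(4-bromo-2,5-dimethoxyphenyl)ethylidene]-6,6-dimethyloxane
Conditions: Zn, TiCl4, TMEDA, cat. PbCl2, THF, 25 °C; then 2 + 9 (2.2 equiv), 2 h; aq. K2CO3, Et3N-washed basic alumina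
Reagents that add atoms: none
Why: Takai–Utimoto alkylidenation: the non-basic zinc/titanium alkylidene reagent from the 1,1-dibromide converts the ester-type carbonyl into the alkenyl ether, the alkylidene substituent turning away from the ring CH2 (no A1,3 strain) and so cis to the ring oxygen (Z), while the short reaction time at 25 °C is meant to spare the hindered secondary bromide.

Step 7
Reactants: 10 (2Z,5R)-5-bromo-2-[2-(4-bromo-2,5-dimethoxyphenyl)ethylidene]-6,6-dimethyloxane
Product: 12 (2R,4R)-4-bromo-2-[(4-bromo-2,5-dimethoxyphenyl)methyl]-3,3-dimethylcyclohexan-1-one, via bromonium aluminium enolate zwitterion 11 (not isolated)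
Conditions: Me2AlCl (2.0 equiv), CH2Cl2, −78 → −20 °C; aq. Rochelle salt
Reagents that add atoms: none
Why: Proposed new method: Me2AlCl binds the enol ether oxygen of 10 and the O–C5 bond (carbocycle numbering, the CMe2 carbon) ionises with anchimeric help from the C4 bromine, which is equatorial and anti-periplanar to that bond, so that the bromonium/Z-aluminium enolate pair 11 forms with C4 untouched; the enolate carbon C6 then attacks C5 anti to bromine and gives ketone 12, whereas return through oxygen only regenerates 10. The closest known reactions are Lewis-acid 1,3 oxygen-to-carbon rearrangements of cyclic enol ethers (Ferrier carbocyclisation, Petasis–Ferrier rearrangement with Me2AlCl) and bromonium-initiated cation–olefin cyclisation, and no such rearrangement of a β-bromo tertiary-alkyl enol ether is known. The carbocycle closes by 6-(enolendo) attack with endo opening of the bromonium at its tertiary carbon through a chair. C6 is controlled by the existing C4 centre and the enol ether geometry: anti opening puts Br equatorial and the Z enolate puts CH2Ar equatorial, hence the cis (2R,4R) ketone. The step needs carbon attack on C5 to beat proton loss, chloride capture and bromine transfer to the enolate carbon; the tertiary C5, the six-membered tether, the absence of any free alkene (no bromonium exchange, so no racemisation) and the proton-scavenging methylaluminium reagent should favour it.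

Step 8
Reactants: 12 (2R,4R)-4-bromo-2-[(4-bromo-2,5-dimethoxyphenyl)methyl]-3,3-dimethylcyclohexan-1-one; 7 dibromomethane
Product: 13 1-bromo-4-{[(1S,3R)-3-bromo-2,2-dimethyl-6-methylidenecyclohexyl]methyl}-2,5-dimethoxybenzene
Conditions: Zn, CH2Br2, TiCl4, THF–CH2Cl2, 0 °C → rt
Reagents that add atoms: none
Why: Takai–Lombardo methylenation: the non-basic gem-dimetallic reagent should methylenate the hindered, enolisable ketone without epimerising the α-centre and without base-induced loss of HBr or cyclopropane formation from the γ-bromide.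

Step 9
Reactants: 13 1-bromo-4-{[(1S,3R)-3-bromo-2,2-dimethyl-6-methylidenecyclohexyl]methyl}-2,5-dimethoxybenzene
Product: 15 cyclocymopol [2-bromo-5-{[(1S,3R)-3-bromo-2,2-dimethyl-6-methylidenecyclohexyl]methyl}benzene-1,4-diol], via bromoquinone 14 (not isolated)
Conditions: CAN (2.5 equiv), MeCN–H2O, 0 °C, 15 min; extract (Et2O); then aq. Na2S2O4, rt, Ar
Reagents that add atoms: water, O
Why: Oxidative demethylation: Ce(IV) oxidises the p-dimethoxyarene to the quinone (oxygens from water, methanol lost) without touching the alkyl bromide, aryl bromide or 1,1-disubstituted alkene, and dithionite reduces the quinone to the hydroquinone under neutral conditions, so the ortho phenol should not add to the exocyclic alkene.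

**Compound list**

1 | 5-methylhex-4-enoic acid | CC(C)=CCCC(=O)O | starting material
2 | (R)-5-bromo-6,6-dimethyloxan-2-one | O=C1CC[C@@H](Br)C(C)(C)O1 | intermediate
3 | 2,5-dimethoxybenzaldehyde | COc1ccc(OC)c(C=O)c1 | starting material
4 | 4-bromo-2,5-dimethoxybenzaldehyde | COc1cc(C=O)c(OC)cc1Br | intermediate
5 | (4-bromo-2,5-dimethoxyphenyl)methanol | COc1cc(CO)c(OC)cc1Br | intermediate
6 | 1-bromo-4-(bromomethyl)-2,5-dimethoxybenzene | COc1cc(CBr)c(OC)cc1Br | intermediate
7 | dibromomethane | BrCBr | starting material
8 | dibromomethyllithium | [Li]C(Br)Br | intermediate (not isolated)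
9 | 1-bromo-4-(2,2-dibromoethyl)-2,5-dimethoxybenzene | COc1cc(CC(Br)Br)c(OC)cc1Br | intermediate
10 | (2Z,5R)-5-bromo-2-[2-(4-bromo-2,5-dimethoxyphenyl)ethylidene]-6,6-dimethyloxane | COc1cc(Br)c(OC)cc1C/C=C1/CC[C@@H](Br)C(C)(C)O1 | intermediate
11 | bromonium / chlorodimethylaluminate Z-enolate zwitterion from 10 | C[Al-](C)(Cl)O/C(CC[C@H]1[Br+]C1(C)C)=C\Cc1cc(OC)c(Br)cc1OC | intermediate (not isolated)
12 | (2R,4R)-4-bromo-2-[(4-bromo-2,5-dimethoxyphenyl)methyl]-3,3-dimethylcyclohexan-1-one (cis) | O=C1CC[C@@H](Br)C(C)(C)[C@H]1Cc1cc(OC)c(Br)cc1OC | intermediate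
13 | 1-bromo-4-{[(1S,3R)-3-bromo-2,2-dimethyl-6-methylidenecyclohexyl]methyl}-2,5-dimethoxybenzene | C=C1CC[C@@H](Br)C(C)(C)[C@H]1Cc1cc(OC)c(Br)cc1OC | intermediate
14 | 2-bromo-5-{[(1S,3R)-3-bromo-2,2-dimethyl-6-methylidenecyclohexyl]methyl}cyclohexa-2,5-diene-1,4-dione | C=C1CC[C@@H](Br)C(C)(C)[C@H]1CC1=CC(=O)C(Br)=CC1=O | intermediate (not isolated)
15 | cyclocymopol, 2-bromo-5-{[(1S,3R)-3-bromo-2,2-dimethyl-6-methylidenecyclohexyl]methyl}benzene-1,4-diol | C=C1CC[C@@H](Br)C(C)(C)[C@H]1Cc1cc(O)c(Br)cc1O | target

**Step count**

Total steps: 9. Longest linear sequence: 8 (steps 2–9, from 3).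

**Steps most likely to fail**

Step 7. The ionised intermediate may lose a proton, capture chloride or pass bromine to the enolate carbon instead of closing the C5–C6 bond, or the tertiary C–O bond may not ionise at all. The fallback closes the carbocycle by the known bromonium-initiated cation–olefin cyclisation of a geranyl arene; it sets out from 6 and comes back at 13, replacing steps 5–8.
- 6-Methylhept-5-en-1-yne F1 is made from 5-bromo-2-methylpent-2-ene and lithium acetylide–ethylenediamine in DMSO.
- Zr-catalysed carboalumination of F1 (Me3Al, cat. Cp2ZrCl2) gives (E)-(2,6-dimethylhepta-1,5-dien-1-yl)dimethylalane F2.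
- Pd(PPh3)4-catalysed coupling of F2 with 6 gives 1-bromo-4-[(2E)-3,7-dimethylocta-2,6-dien-1-yl]-2,5-dimethoxybenzene F3; the benzylic C–Br bond should add to Pd(0) much faster than the electron-rich aryl bromide.
- F3 with bromodiethylsulfonium bromopentachloroantimonate in MeNO2 at −25 °C should cyclise through the same chair to 13, which is separated from endocyclic alkene isomers on AgNO3–silica.
- This cyclisation is not enantiocontrolled by the substrate, so it would give 13 together with the enantiomer of 13 F4. The single enantiomer would come from a chiral Lewis-base promoter for the bromonium transfer or, failing that, from preparative HPLC of 13 on a chiral phase.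

Step 6. Zinc or low-valent titanium may reductively eliminate the β-acyloxy bromide (ring opening back to the alkenoic acid), the lactone carbonyl may react sluggishly, or the Z geometry may erode. The fallback forms the enol ether from the oxygen side, with no reducing metal near the alkyl bromide; it sets out from 6 and comes back at 10, replacing steps 1, 5 and 6.
- Cu-catalysed coupling of 6 with alkyne F1 (CuI, Cs2CO3, MeCN) gives 1-bromo-2,5-dimethoxy-4-(7-methyloct-6-en-2-yn-1-yl)benzene F5.
- NBS in aqueous THF gives the Markovnikov bromohydrin as a racemate, which is resolved by preparative SFC on a chiral phase into (3R)-3-bromo-8-(4-bromo-2,5-dimethoxyphenyl)-2-methyloct-6-yn-2-ol F6 and its (3S) enantiomer F7, the latter set aside.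
- Gold(I)-catalysed 6-exo-dig hydroalkoxylation of F6 ((JohnPhos)Au(MeCN)SbF6, CH2Cl2, 0 °C, Et3N quench) should give 10; anti oxyauration followed by protodeauration with retention places CH2Ar cis to oxygen (Z).

Step 1. Facial discrimination of an alkene whose terminus is a gem-dimethyl group may be poor, and some 5-exo closure may compete. The fallback replaces asymmetric induction by resolution; it sets out from 1 and comes back at 2. Uncatalysed bromolactonisation of 1 (NBS, CH2Cl2) gives the racemic δ-lactone, which is separated by preparative SFC on a chiral phase into 2 and (S)-5-bromo-6,6-dimethyloxan-2-one F8, the latter set aside.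

**Further compounds**

F1 | step 7 | 6-methylhept-5-en-1-yne | C#CCCC=C(C)C
F2 | step 7 | (E)-(2,6-dimethylhepta-1,5-dien-1-yl)dimethylalane | C[Al](C)/C=C(\C)CCC=C(C)C
F3 | step 7 | 1-bromo-4-[(2E)-3,7-dimethylocta-2,6-dien-1-yl]-2,5-dimethoxybenzene | COc1cc(C/C=C(\C)CCC=C(C)C)c(OC)cc1Br
F4 | step 7 | enantiomer of 13, 1-bromo-4-{[(1R,3S)-3-bromo-2,2-dimethyl-6-methylidenecyclohexyl]methyl}-2,5-dimethoxybenzene | C=C1CC[C@H](Br)C(C)(C)[C@@H]1Cc1cc(OC)c(Br)cc1OC
F5 | step 6 | 1-bromo-2,5-dimethoxy-4-(7-methyloct-6-en-2-yn-1-yl)benzene | COc1cc(CC#CCCC=C(C)C)c(OC)cc1Br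
F6 | step 6 | (3R)-3-bromo-8-(4-bromo-2,5-dimethoxyphenyl)-2-methyloct-6-yn-2-ol | COc1cc(CC#CCC[C@@H](Br)C(C)(C)O)c(OC)cc1Br
F7 | step 6 | (3S)-3-bromo-8-(4-bromo-2,5-dimethoxyphenyl)-2-methyloct-6-yn-2-ol | COc1cc(CC#CCC[C@H](Br)C(C)(C)O)c(OC)cc1Br
F8 | step 1 | (S)-5-bromo-6,6-dimethyloxan-2-one | O=C1CC[C@H](Br)C(C)(C)O1
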